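**Retrosynthetic overview**

1. Target ⇐ metal-free reduction of the C2=C3 alkene of the trans-4-aryl-1,4-dihydronaphthalen-1-ol; both stereocentres are already in place.
2. C4–C2′ bond and the C4 centre ⇐ suprafacial aromatic Claisen shift of a trans-2-(naphthyloxy)-1,2-dihydronaphthalen-1-ol. The aryl group arrives at C4 on the face of the C2–O bond, anti to C1–OH, so 1,2-trans becomes 1,4-trans.
3. That allyl aryl ether ⇐ Rh-catalysed asymmetric ring opening of 5-methoxy-7-oxabenzonorbornadiene by the oxygen of 8-methoxynaphthalen-1-ol (sets C1 and C2).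
4. Oxabenzonorbornadiene ⇐ 3-methoxybenzyne + furan [4+2]. The same two C–C bonds close carbocycle B and the benzo-fused 1,4-epoxy bridge ring in one operation.
5. Ring order: the anisole ring and both naphthalene rings are bought; ring B and the temporary oxa-bridge ring form together in the first step; no ring is made later, and the bridge ring is opened in the ring-opening step.

Assumption: 8-methoxynaphthalen-1-ol is bought as a catalogue compound, and the Josiphos ligand is defined as the antipode giving the (1R,2R) series.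

**Route**

Step 1
Reactants: 1 3-bromoanisole; 2 furan
Product: 5 rac-5-methoxy-1,4-dihydro-1,4-epoxynaphthalene, via aryllithium 3 (not isolated), via 3-methoxybenzyne 4 (not isolated)
Conditions: LDA (1.2 equiv), furan (10 equiv), THF, −78 °C → rt
Reagents that add atoms: none
Why: LDA removes H-2 of 1 (flanked by Br and OMe) to give 3, which ejects LiBr to aryne 4, and furan traps 4 in an aryne Diels–Alder [4+2] whose two new C–C bonds close carbocycle B and the benzo-fused 1,4-epoxy bridge ring at once; the bridgeheads are necessarily cis and 5 is racemic.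

Step 2
Reactants: 5 rac-5-methoxy-1,4-dihydro-1,4-epoxynaphthalene; 6 8-methoxynaphthalen-1-ol
Product: 7 (1R,2R)-5-methoxy-2-[(8-methoxynaphthalen-1-yl)oxy]-1,2-dihydronaphthalen-1-ol
Conditions: [Rh(cod)Cl]2 (2.5 mol %), PPF-P(t-Bu)2 (6 mol %, whichever enantiomer leads to 7), 6 (1.5 equiv), THF, 80 °C
Reagents that add atoms: none
Why: Lautens-type Rh(I)/Josiphos asymmetric ring opening, in which rhodium inserts exo into the bridgehead C–O bond next to the methoxy-bearing carbon and the naphthol oxygen attacks SN2′ anti to rhodium, gives the trans-1,2 product with C1 and C2 fixed as (1R,2R) by the ligand; on racemic 5 this is a regiodivergent resolution, so only the (1S,4R) half of 5 gives 7 (at most 50 % based on 5) and the other half gives a separable regioisomer.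

Step 3
Reactants: 7 (1R,2R)-5-methoxy-2-[(8-methoxynaphthalen-1-yl)oxy]-1,2-dihydronaphthalen-1-ol
Product: 9 (1S,4R)-4-(1-hydroxy-8-methoxynaphthalen-2-yl)-5-methoxy-1,4-dihydronaphthalen-1-ol, via ortho-dienone 8 (not isolated)
Conditions: Eu(fod)3 (10 mol %), CHCl3, 55 °C
Reagents that add atoms: none
Why: Aromatic Claisen rearrangement ([3,3]-sigmatropic, Eu(III)-catalysed as known for aryl cycloalkenyl ethers) bonds the naphthyl ortho-carbon to C4 suprafacially, on the face of the breaking C2–O bond and so anti to C1–OH, which transfers the C2 centre to C4 (R) while C1 is untouched, and dienone 8 enolises to the naphthol.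

Step 4
Reactants: 9 (1S,4R)-4-(1-hydroxy-8-methoxynaphthalen-2-yl)-5-methoxy-1,4-dihydronaphthalen-1-ol
Product: 10 (1S,4R)-4-(1-hydroxy-8-methoxynaphthalen-2-yl)-5-methoxy-1,2,3,4-tetrahydronaphthalen-1-ol
Conditions: 2-nitrobenzenesulfonylhydrazide (NBSH, 4 equiv), Et3N, THF, rt
Reagents that add atoms: none
Why: Diimide alkene reduction (diimide made in situ from NBSH) saturates the isolated cis-disubstituted C2=C3 bond by concerted syn hydrogen transfer without touching the arenes or the acid- and hydrogenolysis-prone benzylic C–O bond, and no stereocentre is involved.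

**Compound list**

1 | 3-bromoanisole (1-bromo-3-methoxybenzene) | COc1cccc(Br)c1 | starting material
2 | furan | c1ccoc1 | starting material
3 | (2-bromo-6-methoxyphenyl)lithium | COc1cccc(Br)c1[Li] | intermediate
4 | 3-methoxybenzyne (1-methoxy-2,3-didehydrobenzene) | COC1=CC=CC#C1 | intermediate
5 | rac-5-methoxy-1,4-dihydro-1,4-epoxynaphthalene (racemate; the (1S,4R) enantiomer, which leads to 7, is drawn) | COc1cccc2c1[C@H]1C=C[C@@H]2O1 | intermediate
6 | 8-methoxynaphthalen-1-ol | COc1cccc2cccc(O)c12 | starting material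
7 | (1R,2R)-5-methoxy-2-[(8-methoxynaphthalen-1-yl)oxy]-1,2-dihydronaphthalen-1-ol | COc1cccc2c1C=C[C@@H](Oc1cccc3cccc(OC)c13)[C@@H]2O | intermediate
8 | 2-[(1R,4S)-4-hydroxy-8-methoxy-1,4-dihydronaphthalen-1-yl]-8-methoxynaphthalen-1(2H)-one (ortho-dienone; C2 of the naphthalenone left unspecified, it is lost on enolisation) | COc1cccc2c1[C@@H](C1C=Cc3cccc(OC)c3C1=O)C=C[C@@H]2O | intermediate
9 | (1S,4R)-4-(1-hydroxy-8-methoxynaphthalen-2-yl)-5-methoxy-1,4-dihydronaphthalen-1-ol | COc1cccc2c1[C@@H](c1ccc3cccc(OC)c3c1O)C=C[C@@H]2O | intermediate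
10 | (1S,4R)-4-(1-hydroxy-8-methoxynaphthalen-2-yl)-5-methoxy-1,2,3,4-tetrahydronaphthalen-1-ol | COc1cccc2c1[C@@H](c1ccc3cccc(OC)c3c1O)CC[C@@H]2O | target

**Count**

Total step count: 4. Longest linear sequence: 4 steps (1 → 5 → 7 → 9 → 10).

**Steps most likely to fail, with fallbacks**

Step 2. The substrate is racemic and unsymmetrical, and the peri-substituted naphthol is a hindered nucleophile, so regiocontrol, ee and rate are all uncertain. The fallback sets out from 5 and comes back at 7. Racemic 5 is opened with 6 under an achiral catalyst ([Rh(cod)Cl]2/dppf, THF, 80 °C), where the methoxy group alone directs cleavage of the proximal C–O bond, to give rac-(1R,2R)-5-methoxy-2-[(8-methoxynaphthalen-1-yl)oxy]-1,2-dihydronaphthalen-1-ol F1. F1 is then resolved by lipase acylation (CAL-B, vinyl acetate, MTBE), which turns the unwanted antipode into (1S,2S)-5-methoxy-2-[(8-methoxynaphthalen-1-yl)oxy]-1,2-dihydronaphthalen-1-yl acetate F2 and leaves 7, separated on silica.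

Step 3. Lewis-acid ionisation of the doubly activated allylic ether can lead to loss of the naphthol and aromatisation instead of the [3,3] shift. The fallback sets out from 7 and comes back at 9. The C1 hydroxyl is silylated (TBSCl, imidazole, DMF) to tert-butyl{[(1R,2R)-5-methoxy-2-[(8-methoxynaphthalen-1-yl)oxy]-1,2-dihydronaphthalen-1-yl]oxy}dimethylsilane F3. F3 is rearranged thermally without Lewis acid (N,N-diethylaniline, 180 °C) to 2-[(1R,4S)-4-(tert-butyldimethylsilyloxy)-8-methoxy-1,4-dihydronaphthalen-1-yl]-8-methoxynaphthalen-1-ol F4, and TBAF in THF returns 9.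

Step 4. Diimide may be slow on the flanked ring alkene, and 9 dehydrates easily to a 1-arylnaphthalene. The fallback sets out from 9 and comes back at 10. Both hydroxyls are capped (TESCl, imidazole, DMF) to triethyl{[(1S,4R)-5-methoxy-4-{8-methoxy-1-[(triethylsilyl)oxy]naphthalen-2-yl}-1,4-dihydronaphthalen-1-yl]oxy}silane F5. F5 is hydrogenated over a heterogeneous catalyst (H2, Pt/C, EtOAc) to triethyl{[(1S,4R)-5-methoxy-4-{8-methoxy-1-[(triethylsilyl)oxy]naphthalen-2-yl}-1,2,3,4-tetrahydronaphthalen-1-yl]oxy}silane F6, and TBAF in THF releases 10.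

**Further compounds**

F1 | step 2 | rac-(1R,2R)-5-methoxy-2-[(8-methoxynaphthalen-1-yl)oxy]-1,2-dihydronaphthalen-1-ol (racemate, one enantiomer drawn) | COc1cccc2c1C=C[C@@H](Oc1cccc3cccc(OC)c13)[C@@H]2O
F2 | step 2 | (1S,2S)-5-methoxy-2-[(8-methoxynaphthalen-1-yl)oxy]-1,2-dihydronaphthalen-1-yl acetate | COc1cccc2c1C=C[C@H](Oc1cccc3cccc(OC)c13)[C@H]2OC(C)=O
F3 | step 3 | tert-butyl{[(1R,2R)-5-methoxy-2-[(8-methoxynaphthalen-1-yl)oxy]-1,2-dihydronaphthalen-1-yl]oxy}dimethylsilane | COc1cccc2c1C=C[C@@H](Oc1cccc3cccc(OC)c13)[C@@H]2O[Si](C)(C)C(C)(C)C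
F4 | step 3 | 2-[(1R,4S)-4-(tert-butyldimethylsilyloxy)-8-methoxy-1,4-dihydronaphthalen-1-yl]-8-methoxynaphthalen-1-ol | COc1cccc2c1[C@@H](c1ccc3cccc(OC)c3c1O)C=C[C@@H]2O[Si](C)(C)C(C)(C)C
F5 | step 4 | triethyl{[(1S,4R)-5-methoxy-4-{8-methoxy-1-[(triethylsilyl)oxy]naphthalen-2-yl}-1,4-dihydronaphthalen-1-yl]oxy}silane | COc1cccc2c1[C@@H](c1ccc3cccc(OC)c3c1O[Si](CC)(CC)CC)C=C[C@@H]2O[Si](CC)(CC)CC
F6 | step 4 | triethyl{[(1S,4R)-5-methoxy-4-{8-methoxy-1-[(triethylsilyl)oxy]naphthalen-2-yl}-1,2,3,4-tetrahydronaphthalen-1-yl]oxy}silane | COc1cccc2c1[C@@H](c1ccc3cccc(OC)c3c1O[Si](CC)(CC)CC)CC[C@@H]2O[Si](CC)(CC)CC
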